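## Retrosynthetic overview

- **Feature:** ring A (C4a–C5–C6–C7–C8–C8a) carries oxygen on C5, C7 and C8a (O1), the alternating pattern of a folded tricarbonyl chain, plus one extra OMe on C8. Ring C (O1, C2, C3, C4, C4a, C8a) is kept intact as a 4-pyranone, which stands for the rest of the masked polyketone and pins C4a and C8a.
- Target ⇒ 7-O-methylation ⇒ 5,7-dihydroxy-8-methoxyflavone ⇒ cut C5–C6 (intramolecular Claisen condensation, then aromatisation) ⇒ 6-aryl-4-pyranone with CO2Me on the future C4a and CH(OMe)C(O)CH3 on the future C8a.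
- Pyranone ⇒ cut O1–C2 (oxa-Michael closure) and C4–C4a (C-acylation) ⇒ ketal-masked methyl 4-methoxy-3,5-dioxohexanoate + 3-(2,3,4,5-tetramethoxyphenyl)propynoyl chloride.
- β-Keto ester ⇒ methyl acetoacetate (diazo transfer, O–H insertion of MeOH, ketal) + methyl acetate (crossed Claisen). Acid chloride ⇒ 1,2,3,4-tetramethoxybenzene (formylation, Corey–Fuchs homologation, carboxylation).
- Order of rings: B is bought, C is closed in step 9, A is closed in step 11.

Key step: step 11

Assumption: every intermediate with the CH(OMe) stereocentre is used as the racemate, because this carbon becomes the planar C8 of ring A in step 11. The target has no stereocentre. Flavone numbering is used for "future" positions.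

## Route

Step 1
Reactants: 1 methyl acetoacetate
Product: 2 methyl 2-diazo-3-oxobutanoate
Conditions: 4-acetamidobenzenesulfonyl azide, Et3N, MeCN, 0 °C to rt
Reagents that add atoms: 4-acetamidobenzenesulfonyl azide, CC(=O)Nc1ccc(cc1)S(=O)(=O)N=[N+]=[N-]
Why: Regitz diazo transfer, in which the amine-generated enolate of the active methylene attacks the terminal azide nitrogen and the adduct collapses to the diazo compound and the sulfonamide, is standard for β-keto esters.

Step 2
Reactants: 2 methyl 2-diazo-3-oxobutanoate
Product: 3 methyl 2-methoxy-3-oxobutanoate (racemic)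
Conditions: Rh2(OAc)4 (1 mol %), MeOH (5 equiv), CH2Cl2, reflux
Reagents that add atoms: methanol, CO
Why: Rhodium-carbenoid O–H insertion places the future C8 methoxy group without exposing an α-halo-β-keto ester to methoxide (retro-Claisen cleavage), and the new stereocentre is racemic and is erased in step 11.

Step 3
Reactants: 3 methyl 2-methoxy-3-oxobutanoate
Product: 4 methyl 2-methoxy-2-(2-methyl-1,3-dioxolan-2-yl)acetate (racemic)
Conditions: HOCH2CH2OH (3 equiv), p-TsOH·H2O (cat.), toluene, Dean–Stark reflux
Reagents that add atoms: ethylene glycol, OCCO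
Why: In this acid-catalysed ketalisation with azeotropic water removal only the ketone can form the dioxolane, which masks the acetyl group (future C6–C7) so that the later β-keto ester has a single acidic site.

Step 4
Reactants: 4 methyl 2-methoxy-2-(2-methyl-1,3-dioxolan-2-yl)acetate; 5 methyl acetate
Product: 7 methyl 4-methoxy-4-(2-methyl-1,3-dioxolan-2-yl)-3-oxobutanoate (racemic), via lithium enolate of methyl acetate 6 (not isolated)
Conditions: 5 (3.5 equiv), LiN(iPr)2 (LDA, 3.5 equiv), THF, −78 °C; then 4, −78 to −20 °C; AcOH quench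
Reagents that add atoms: none
Why: In this crossed Claisen condensation the preformed enolate 6, in excess so that a second equivalent deprotonates the product, should add to the α-alkoxy-activated ester of 4 faster than it abstracts the hindered α-proton, and the product enolate protects the new ketone.

Step 5
Reactants: 8 1,2,3,4-tetramethoxybenzene
Product: 10 2,3,4,5-tetramethoxybenzaldehyde, via aryl iminium chloride 9 (not isolated)
Conditions: POCl3, DMF, 0 to 80 °C; then ice-water
Reagents that add atoms: N,N-dimethylformamide, CN(C)C=O; water, O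
Why: In this Vilsmeier–Haack formylation the two free ring positions are equivalent by symmetry and each has an ortho and a para methoxy group, so one monoaldehyde is expected, and the formyl group deactivates the ring toward a second attack.

Step 6
Reactants: 10 2,3,4,5-tetramethoxybenzaldehyde
Product: 11 1-(2,2-dibromoethenyl)-2,3,4,5-tetramethoxybenzene
Conditions: CBr4 (2 equiv), PPh3 (4 equiv), CH2Cl2, 0 °C
Reagents that add atoms: carbon tetrabromide, BrC(Br)(Br)Br
Why: In this first stage of the Corey–Fuchs sequence the ylide Ph3P=CBr2 formed in the flask olefinates the aldehyde in a Wittig reaction, and aryl methyl ethers are inert.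

Step 7
Reactants: 11 1-(2,2-dibromoethenyl)-2,3,4,5-tetramethoxybenzene
Product: 13 3-(2,3,4,5-tetramethoxyphenyl)prop-2-ynoic acid, via lithium arylacetylide 12 (not isolated)
Conditions: n-BuLi (2.2 equiv), THF, −78 to 0 °C; CO2, −78 °C to rt; 1 M HCl
Reagents that add atoms: carbon dioxide, O=C=O
Why: In this second stage of the Corey–Fuchs sequence bromine–lithium exchange, Fritsch–Buttenberg–Wiechell-type loss of LiBr and deprotonation give acetylide 12, which CO2 carboxylates in the same flask.

Step 8
Reactants: 13 3-(2,3,4,5-tetramethoxyphenyl)prop-2-ynoic acid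
Product: 14 3-(2,3,4,5-tetramethoxyphenyl)prop-2-ynoyl chloride
Conditions: (COCl)2 (1.3 equiv), DMF (cat.), CH2Cl2, 0 °C to rt; concentrated and used crude
Reagents that add atoms: oxalyl chloride, O=C(Cl)C(=O)Cl
Why: Acid chloride formation through the catalytic chloroiminium species runs at or below room temperature, which is mild enough to avoid addition of HCl across the triple bond.

Step 9
Reactants: 7 methyl 4-methoxy-4-(2-methyl-1,3-dioxolan-2-yl)-3-oxobutanoate; 14 3-(2,3,4,5-tetramethoxyphenyl)prop-2-ynoyl chloride
Product: 16 methyl 2-[methoxy(2-methyl-1,3-dioxolan-2-yl)methyl]-4-oxo-6-(2,3,4,5-tetramethoxyphenyl)-4H-pyran-3-carboxylate (racemic), via alkynoyl tricarbonyl compound 15 (not isolated)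
Conditions: MgCl2 (1.2 equiv), pyridine (2.5 equiv), CH2Cl2, 0 °C to rt; cold 0.5 M HCl wash; crude 15, DMAP (20 mol %), DMF, 40 °C
Reagents that add atoms: none
Why: C-acylation of the chelated magnesium enolate of a β-keto ester is followed by the classical closure of an alkynoyl 1,3-dicarbonyl compound to a 4-pyranone, in which the enol oxygen of the aliphatic ketone adds to the ynone β-carbon (6-endo-dig oxa-Michael addition, O1–C2 of the flavone), and DMAP, by adding first to that same carbon, steers the closure away from the 5-exo-dig furanone.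

Step 10
Reactants: 16 methyl 2-[methoxy(2-methyl-1,3-dioxolan-2-yl)methyl]-4-oxo-6-(2,3,4,5-tetramethoxyphenyl)-4H-pyran-3-carboxylate
Product: 17 methyl 2-(1-methoxy-2-oxopropyl)-4-oxo-6-(2,3,4,5-tetramethoxyphenyl)-4H-pyran-3-carboxylate (racemic)
Conditions: 3 M aq. HCl, THF, 45 °C
Reagents that add atoms: water, O
Why: Acid hydrolysis of this dioxolane is slowed by the neighbouring OMe and pyranone groups, hence the strong aqueous acid and gentle heating, which the 4-pyranone, the doubly flanked conjugated methyl ester and the aryl methyl ethers tolerate.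

Step 11
Reactants: 17 methyl 2-(1-methoxy-2-oxopropyl)-4-oxo-6-(2,3,4,5-tetramethoxyphenyl)-4H-pyran-3-carboxylate
Product: 20 5,7-dihydroxy-8-methoxy-2-(2,3,4,5-tetramethoxyphenyl)-4H-chromen-4-one, via dilithium dianion 18 (not isolated), via chromene-4,5,7-trione tautomer 19 (not isolated)
Conditions: LiN(iPr)2 (LDA, 3.3 equiv), THF, −78 °C, slow addition of 17 to the base; −78 °C to rt; then 1 M HCl
Reagents that add atoms: none
Why: Proposed new method: the first equivalent of base removes the most acidic proton, the CH(OMe) methine conjugated with the acetyl group and vinylogously with the pyranone, a second equivalent deprotonates the acetyl CH3, and the terminal carbanion of dianion 18, its most nucleophilic site as in β-dicarbonyl dianions, adds to the ester carbonyl on pyranone C3 (new C5–C6 bond of the flavone) with loss of methoxide to give trione 19. Ring A closes in the 6-exo-trig mode, and 19 enolises at once to the 5,7-bis-phenoxide, an irreversible aromatisation that drains every reversible proton transfer and addition before it. The closest known reaction types are the Dieckmann-type closure of methyl 2-(2-oxopropyl)benzoates to naphthalene-1,3-diols and the biomimetic Claisen folding of 3,5,7-triketo esters to acylphloroglucinols, whereas a 4-pyranone-3-carboxylate has not served as the template. No stereocentre is created, and the racemic CH(OMe) centre of 17 becomes the sp2 carbon C8. The step needs C- over O-acylation and one carbanion and one carbonyl out of several: the methine carbanion could only close a four-membered ring, the pyranone C4 carbonyl lies trans to the side chain across the C2=C3 double bond and is out of reach, and lithium chelation between the enolate oxygen and the adjacent OMe turns the CH2 terminus rather than the oxygen toward the ester, while any enol lactone that forms is reopened by the liberated LiOMe. The bulky amide base does not add to the ring and the delocalised negative charge shields pyranone C2 and C6 from methoxide, so ring C stays closed, and since ring C decides which carbon is C4a and which is C8a, only the 8-methoxy isomer can form, never the 6-methoxy one.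

Step 12
Reactants: 20 5,7-dihydroxy-8-methoxy-2-(2,3,4,5-tetramethoxyphenyl)-4H-chromen-4-one
Product: 21 5-hydroxy-7,8-dimethoxy-2-(2,3,4,5-tetramethoxyphenyl)-4H-chromen-4-one (target)
Conditions: MeI (1.1 equiv), K2CO3 (1.5 equiv), acetone, rt to 40 °C
Reagents that add atoms: iodomethane, CI
Why: In this Williamson-type O-methylation under weak base the 7-OH is the free and most acidic phenol, while the 5-OH is held in a hydrogen bond to the C4 carbonyl and stays unreacted with a slight excess of MeI, the usual selectivity of 5,7-dihydroxyflavones.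

## Compound list

| No. | Name | SMILES | Role |
|---|---|---|---|
| 1 | methyl acetoacetate | CC(=O)CC(=O)OC | starting material |
| 2 | methyl 2-diazo-3-oxobutanoate | CC(=O)C(=[N+]=[N-])C(=O)OC | intermediate |
| 3 | methyl 2-methoxy-3-oxobutanoate (racemic) | CC(=O)C(OC)C(=O)OC | intermediate |
| 4 | methyl 2-methoxy-2-(2-methyl-1,3-dioxolan-2-yl)acetate (racemic) | COC(=O)C(OC)C1(C)OCCO1 | intermediate |
| 5 | methyl acetate | COC(C)=O | starting material |
| 6 | lithium enolate of methyl acetate (not isolated) | [Li+].[O-]C(=C)OC | intermediate |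
| 7 | methyl 4-methoxy-4-(2-methyl-1,3-dioxolan-2-yl)-3-oxobutanoate (racemic) | COC(=O)CC(=O)C(OC)C1(C)OCCO1 | intermediate |
| 8 | 1,2,3,4-tetramethoxybenzene | COc1ccc(OC)c(OC)c1OC | starting material |
| 9 | N,N-dimethyl(2,3,4,5-tetramethoxybenzylidene)iminium chloride (not isolated) | COc1cc(C=[N+](C)C)c(OC)c(OC)c1OC.[Cl-] | intermediate |
| 10 | 2,3,4,5-tetramethoxybenzaldehyde | COc1cc(C=O)c(OC)c(OC)c1OC | intermediate |
| 11 | 1-(2,2-dibromoethenyl)-2,3,4,5-tetramethoxybenzene | COc1cc(C=C(Br)Br)c(OC)c(OC)c1OC | intermediate |
| 12 | lithium (2,3,4,5-tetramethoxyphenyl)acetylide (not isolated) | [Li]C#Cc1cc(OC)c(OC)c(OC)c1OC | intermediate |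
| 13 | 3-(2,3,4,5-tetramethoxyphenyl)prop-2-ynoic acid | COc1cc(C#CC(=O)O)c(OC)c(OC)c1OC | intermediate |
| 14 | 3-(2,3,4,5-tetramethoxyphenyl)prop-2-ynoyl chloride | COc1cc(C#CC(=O)Cl)c(OC)c(OC)c1OC | intermediate |
| 15 | methyl 2-[2-methoxy-2-(2-methyl-1,3-dioxolan-2-yl)acetyl]-3-oxo-5-(2,3,4,5-tetramethoxyphenyl)pent-4-ynoate (drawn as the triketo tautomer, largely enolised, not isolated) | COC(=O)C(C(=O)C#Cc1cc(OC)c(OC)c(OC)c1OC)C(=O)C(OC)C1(C)OCCO1 | intermediate |
| 16 | methyl 2-[methoxy(2-methyl-1,3-dioxolan-2-yl)methyl]-4-oxo-6-(2,3,4,5-tetramethoxyphenyl)-4H-pyran-3-carboxylate (racemic) | COC(=O)c1c(C(OC)C2(C)OCCO2)oc(-c2cc(OC)c(OC)c(OC)c2OC)cc1=O | intermediate |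
| 17 | methyl 2-(1-methoxy-2-oxopropyl)-4-oxo-6-(2,3,4,5-tetramethoxyphenyl)-4H-pyran-3-carboxylate (racemic) | COC(=O)c1c(C(OC)C(C)=O)oc(-c2cc(OC)c(OC)c(OC)c2OC)cc1=O | intermediate |
| 18 | dilithium dianion of 17 (one resonance form, not isolated) | [Li+].[Li+].C=C([O-])C(OC)=C1OC(=CC([O-])=C1C(=O)OC)c1cc(OC)c(OC)c(OC)c1OC | intermediate |
| 19 | 8-methoxy-2-(2,3,4,5-tetramethoxyphenyl)-6H-chromene-4,5,7(8H)-trione (not isolated) | COC1C(=O)CC(=O)c2c1oc(-c1cc(OC)c(OC)c(OC)c1OC)cc2=O | intermediate |
| 20 | 5,7-dihydroxy-8-methoxy-2-(2,3,4,5-tetramethoxyphenyl)-4H-chromen-4-one | COc1cc(-c2cc(=O)c3c(O)cc(O)c(OC)c3o2)c(OC)c(OC)c1OC | intermediate |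
| 21 | 5-hydroxy-7,8-dimethoxy-2-(2,3,4,5-tetramethoxyphenyl)-4H-chromen-4-one | COc1cc(-c2cc(=O)c3c(O)cc(OC)c(OC)c3o2)c(OC)c(OC)c1OC | target |

Total step count: 12.
Longest linear sequence: 8 steps (steps 1–4 or steps 5–8, then steps 9–12).

## Steps most likely to fail

**1. Step 11.**
- **What may go wrong:** the second deprotonation may be incomplete. Addition may be sluggish because the ester is conjugated with the delocalised anion. The enolate oxygen may be acylated to an enol lactone. Liberated methoxide may open the pyranone.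
- **Fallback (known chemistry; ring A is bought and ring C is built last):** the fallback sets out from aldehyde 10.
  - Aldehyde 10 is condensed with commercial 1-(2-hydroxy-3,4,6-trimethoxyphenyl)ethanone, CC(=O)c1c(O)c(OC)c(OC)cc1OC, under Claisen–Schmidt conditions (KOH, EtOH, rt). This should give (E)-1-(2-hydroxy-3,4,6-trimethoxyphenyl)-3-(2,3,4,5-tetramethoxyphenyl)prop-2-en-1-one F1.
  - I2 (cat.) in DMSO at 130 °C closes and dehydrogenates F1 to 5,7,8-trimethoxy-2-(2,3,4,5-tetramethoxyphenyl)-4H-chromen-4-one F2.
  - BCl3 (CH2Cl2, −78 to 0 °C) cleaves only the 5-OMe group, which binds boron together with the C4 carbonyl. The temperature is too low for a Wessely–Moser ring isomerisation.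
  - The route is rejoined at target 21.

**2. Step 9.**
- **What may go wrong:** the enolate may be acylated on oxygen instead of carbon. The enol oxygen may close on the wrong alkyne carbon (5-exo-dig), since the electron-rich aryl group weakens the polarisation of the ynone.
- **Fallback:** the carbon to be attacked is marked by a leaving group. The fallback sets out from acid 13.
  - Acid 13 is hydrochlorinated (LiCl, AcOH, 90 °C, anti addition) to (Z)-3-chloro-3-(2,3,4,5-tetramethoxyphenyl)prop-2-enoic acid F3.
  - (COCl)2 with catalytic DMF converts F3 into (Z)-3-chloro-3-(2,3,4,5-tetramethoxyphenyl)prop-2-enoyl chloride F4.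
  - Acylation of the magnesium enolate of 7 (MgCl2, pyridine, CH2Cl2) with F4 should give methyl (Z)-5-chloro-2-[2-methoxy-2-(2-methyl-1,3-dioxolan-2-yl)acetyl]-3-oxo-5-(2,3,4,5-tetramethoxyphenyl)pent-4-enoate F5.
  - Et3N in MeCN closes the ring by addition–elimination at the chlorine-bearing carbon, so no five-membered ring can arise.
  - The route is rejoined at 16.

**3. Step 4.**
- **What may go wrong:** the α-proton of 4 may be abstracted, followed by β-elimination that opens the dioxolane. Addition to the hindered ester may be slow while the methyl acetate enolate self-condenses.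
- **Fallback:** the strong base is avoided altogether. The fallback sets out from ester 4.
  - Ester 4 is saponified (LiOH, THF/H2O, rt; cold acidification to pH 3) to 2-methoxy-2-(2-methyl-1,3-dioxolan-2-yl)acetic acid F6.
  - 1,1'-Carbonyldiimidazole (THF, rt) activates F6 as 1-(1H-imidazol-1-yl)-2-methoxy-2-(2-methyl-1,3-dioxolan-2-yl)ethan-1-one F7.
  - F7 is treated with Mg(O2CCH2CO2Me)2 (from potassium methyl malonate, MgCl2 and Et3N) in a Masamune–Brooks decarboxylative Claisen condensation under nearly neutral conditions.
  - The route is rejoined at 7.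

## Further compounds

F1 | step 11 | (E)-1-(2-hydroxy-3,4,6-trimethoxyphenyl)-3-(2,3,4,5-tetramethoxyphenyl)prop-2-en-1-one | COc1cc(/C=C/C(=O)c2c(O)c(OC)c(OC)cc2OC)c(OC)c(OC)c1OC
F2 | step 11 | 5,7,8-trimethoxy-2-(2,3,4,5-tetramethoxyphenyl)-4H-chromen-4-one | COc1cc(-c2cc(=O)c3c(OC)cc(OC)c(OC)c3o2)c(OC)c(OC)c1OC
F3 | step 9 | (Z)-3-chloro-3-(2,3,4,5-tetramethoxyphenyl)prop-2-enoic acid | OC(=O)/C=C(\Cl)c1cc(OC)c(OC)c(OC)c1OC
F4 | step 9 | (Z)-3-chloro-3-(2,3,4,5-tetramethoxyphenyl)prop-2-enoyl chloride | ClC(=O)/C=C(\Cl)c1cc(OC)c(OC)c(OC)c1OC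
F5 | step 9 | methyl (Z)-5-chloro-2-[2-methoxy-2-(2-methyl-1,3-dioxolan-2-yl)acetyl]-3-oxo-5-(2,3,4,5-tetramethoxyphenyl)pent-4-enoate | COC(=O)C(C(=O)/C=C(\Cl)c1cc(OC)c(OC)c(OC)c1OC)C(=O)C(OC)C1(C)OCCO1
F6 | step 4 | 2-methoxy-2-(2-methyl-1,3-dioxolan-2-yl)acetic acid (racemic) | OC(=O)C(OC)C1(C)OCCO1
F7 | step 4 | 1-(1H-imidazol-1-yl)-2-methoxy-2-(2-methyl-1,3-dioxolan-2-yl)ethan-1-one (racemic) | O=C(C(OC)C1(C)OCCO1)n1ccnc1
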